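In the alpha run the electrophile falls from 13.6% at 3.00 min to 2.5% at 6.00 min. The beta run, with 0.19 M of free base against 0.061 M, shows 12.6% and 3.3% at those times.

all flasks: electrophile 0.10 M

| charge | nucleophile | free base | remark | time |
|---|---|---|---|---|
| alpha | 0.25 M | 0.061 M | run made earlier |  |
| beta | 0.25 M | 0.19 M | run made earlier |  |
| summer | 0.250 M | 0.110 M |  | 30 min |
| midnight | 0.250 M | 0.220 M |  | 30 min |

| run | time / min | electrophile / % | product / % |
|---|---|---|---|
| alpha | 3.00 | 13.6 | 79.8 |
| alpha | 6.00 | 2.5 | 87.0 |
| alpha | 10.0 | 1.1 | 89.8 |
| alpha | 12.0 | 1.1 | 90.2 |
| alpha | 15.0 | 0.9 | 89.2 |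
| alpha | 20.0 | 0.5 | 90.9 |
| beta | 1.00 | 39.8 | 55.4 |
| beta | 3.00 | 12.6 | 80.3 |
| beta | 6.00 | 3.3 | 87.6 |
| beta | 10.0 | 1.1 | 90.7 |
| beta | 12.0 | 0.1 | 89.8 |
| beta | 15.0 | 0 | 90.7 |
| beta | 20.0 | 0.1 | 90.2 |

(scatter of a reading: 0.5 percentage points)

- a reading or a percentage of product counts all its forms, free or not
- what has gone from electrophile into another species counts as reacted, even if it can come back

- part of the electrophile that has reacted at the end, summer
- part of the electrophile that has reacted at the end, midnight
- what raising the concentration of free base from its lowest to its highest value here does to the part of the electrophile that has reacted (changes below 5 percentage points count as none) (it rises / it falls / no change)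

I read a first-order loss of 0.565 min⁻¹ in alpha and 0.447 min⁻¹ in beta, and a scatter of 0.5 percentage points on a reading as low as 2.5% is too coarse to rank the two.

I assume the reaction sets acid free. Each product formed then costs one nucleophile as reactant and, at worst, a second that takes up the acid. Dividing the two rates removes time: nucleophile goes at most twice as fast as product forms. I carry the nucleophile cover, the charged nucleophile over twice the charged electrophile, which is 1.25. Above one, the electrophile is the limiting reagent even if free base takes no acid, and free base does not enter the number. Alpha and beta have the same cover as summer and midnight, and it stands above one.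

So I expect no trend, with summer and midnight ending near the last electrophile readings, 0.5% in alpha and 0.1% in beta. The cover says nothing of speed, so it needs a second number: at beta's rate the half-life is 1.55 min, and 30 min holds 19.4 of them. At worst, 20.0% of the nucleophile stays free.

The forecast gives 99.7%, 99.9% and no change: "Free base therefore has little kinetic effect."

The flasks give 99.8% for summer and 99.9% for midnight, and for the trend no change, a difference of 0.016 points.

    electrophile + nucleophile → acid set free + product (k = 4.40 M⁻¹ min⁻¹)
    acid set free + free base ⇌ salt of the base, settled at all times (K = 300 M⁻¹)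
    crystals ⇌ product, rate k3*(cs3 - [product]) while solid is left; crystals form when [product] > cs3 (solubility = 0.0890 M, k = 0.280 min⁻¹)
    nucleophile + acid set free ⇌ protonated nucleophile, settled at all times (K = 2200 M⁻¹)
    electrophile ⇌ dormant form (K = 9.90, k = 0.0750 min⁻¹)

Summer still has 32.3% of its nucleophile free at 30.0 min, more than the floor of 20.0%. A neighbour of summer charged with 0.062 M of nucleophile has a cover of 0.310, and it ends at 93.2% reacted, with 6.79% of its electrophile left.

(The earlier runs and the new flask were generated by integration with constants of no real substance; the scatter is artificial.)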